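**Retrosynthetic overview**
1. The last disconnection is the ring A benzyl ether: 17 gives the target 18 with BCl3.
2. The key disconnection is the lactone O–C6 bond of the seven-membered ring. It rests on three neighbouring carbons of ring B (the benzene ring of the chromanone): C8 carries the free OH, C7 the diaryl ether oxygen and C6 the lactone oxygen. Oxidation of the C8 phenol lets the ring A carboxyl add ipso at C7 (six-membered spirolactone), and a 1,2-acyloxy shift to C6–H gives the seven-membered lactone.
3. The diaryl ether O–C bond is made by SNAr of a 7-hydroxychromanone on a ring A aryl fluoride flanked by formyl and ester. O8 is masked as a 4-methoxybenzyl ether for this step, because a free phenoxide next to the new ether could let the activated ring A migrate from O7 to O8 (Smiles rearrangement). The ester is a 4-methoxybenzyl ester, so one acidolysis frees acid and phenol without base.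
4. Ring A comes from 3-fluoro-5-methylphenol (para-bromination, benzylation, ortho-lithiation/formylation, carbonylation). Ring B comes from 3,4,5-trimethoxytoluene via 5-methylpyrogallol and 3,3-dimethylacrylic acid.
5. Ring order: pyranone ring (step 6), then the transient six-membered spirolactone and the seven-membered lactone (both step 10).

Key step: step 10

Assumption: the target has no stereocentre; the spiro carbon of 16 should form racemic and is lost on rearomatisation, so no stereocontrol is planned.

**Route**

Step 1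
Reactants: 1 3-fluoro-5-methylphenol
Product: 2 4-bromo-3-fluoro-5-methylphenol
Conditions: NBS (1.0 equiv), MeCN, 0 °C
Reagents that add atoms: N-bromosuccinimide, O=C1CCC(=O)N1Br
Why: Electrophilic aromatic bromination should go para to the OH, as is usual for 3,5-disubstituted phenols, and any ortho isomer would be removed by chromatography.

Step 2
Reactants: 2 4-bromo-3-fluoro-5-methylphenol
Product: 3 5-(benzyloxy)-2-bromo-1-fluoro-3-methylbenzene
Conditions: BnBr, K2CO3, DMF, 20 °C
Reagents that add atoms: benzyl bromide, BrCc1ccccc1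
Why: Williamson ether synthesis on the only acidic group of the molecule.

Step 3
Reactants: 3 5-(benzyloxy)-2-bromo-1-fluoro-3-methylbenzene
Product: 5 6-(benzyloxy)-3-bromo-2-fluoro-4-methylbenzaldehyde, via aryllithium 4 (not isolated)
Conditions: LiN(iPr)2 (1.1 equiv), THF, −78 °C; DMF, −78 to 0 °C; 1 M HCl
Reagents that add atoms: N,N-dimethylformamide, CN(C)C=O
Why: Directed ortho-metalation removes the most acidic ring proton, the one between F and OBn; the amide base does not exchange the bromide, −78 °C holds back LiF loss to an aryne, and DMF formylates the aryllithium.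

Step 4
Reactants: 5 6-(benzyloxy)-3-bromo-2-fluoro-4-methylbenzaldehyde
Product: 6 4-methoxybenzyl 4-(benzyloxy)-2-fluoro-3-formyl-6-methylbenzoate
Conditions: Pd(OAc)2 (5 mol %), Xantphos (6 mol %), CO (1 atm), 4-methoxybenzyl alcohol (3 equiv), Et3N (2 equiv), toluene, 90 °C
Reagents that add atoms: carbon monoxide, [C-]#[O+]; 4-methoxybenzyl alcohol, COc1ccc(CO)cc1
Why: Palladium-catalysed alkoxycarbonylation of the aryl bromide (oxidative addition to zerovalent palladium, CO insertion, alcoholysis) tolerates the aldehyde, and the wide-bite-angle ligand is suited to a bromide with two ortho substituents.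

Step 5
Reactants: 7 3,4,5-trimethoxytoluene
Product: 8 5-methylpyrogallol (5-methylbenzene-1,2,3-triol)
Conditions: BBr3 (3.5 equiv), CH2Cl2, −78 to 20 °C; H2O
Reagents that add atoms: none
Why: Lewis acid cleavage of the three aryl methyl ethers (bromide attacks the methyl of the boron-complexed ether).

Step 6
Reactants: 8 5-methylpyrogallol; 9 3,3-dimethylacrylic acid
Product: 11 7,8-dihydroxy-2,2,5-trimethylchroman-4-one, via aryl enone 10 (not isolated)
Conditions: P2O5/MeSO3H, 70 °C, argon
Reagents that add atoms: none
Why: Friedel–Crafts acylation at the only type of free ring position (ortho to one OH, para to another, the triol being symmetric) is followed by intramolecular oxa-Michael addition of the flanking OH, which closes the pyranone ring as a single regioisomer.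

Step 7
Reactants: 11 7,8-dihydroxy-2,2,5-trimethylchroman-4-one
Product: 13 7-hydroxy-8-[(4-methoxybenzyl)oxy]-2,2,5-trimethylchroman-4-one, via disodium catecholate 12 (not isolated)
Conditions: NaH (2.1 equiv), DMSO, 20 °C, argon; 4-methoxybenzyl chloride (1.0 equiv), 20 °C; aq. NH4Cl
Reagents that add atoms: 4-methoxybenzyl chloride, COc1ccc(CCl)cc1
Why: Regioselective mono-O-alkylation of a catechol dianion: the 7-oxide is delocalised into the para C4 carbonyl and the 8-oxide is not, so the 8-oxide is the stronger nucleophile and should take the single equivalent of halide.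

Step 8
Reactants: 13 7-hydroxy-8-[(4-methoxybenzyl)oxy]-2,2,5-trimethylchroman-4-one; 6 4-methoxybenzyl 4-(benzyloxy)-2-fluoro-3-formyl-6-methylbenzoate
Product: 14 4-methoxybenzyl 4-(benzyloxy)-3-formyl-2-({8-[(4-methoxybenzyl)oxy]-2,2,5-trimethyl-4-oxochroman-7-yl}oxy)-6-methylbenzoate
Conditions: Cs2CO3 (1.3 equiv), DMSO, 60 °C, argon
Reagents that add atoms: none
Why: Nucleophilic aromatic substitution (addition–elimination) at a fluoride whose two ortho carbonyl groups stabilise the Meisenheimer adduct; the 7-OH is the only free phenol and O8 is blocked, so the ether can form only at O7 and cannot migrate afterwards.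

Step 9
Reactants: 14 the fully protected diaryl ether
Product: 15 4-(benzyloxy)-3-formyl-2-[(8-hydroxy-2,2,5-trimethyl-4-oxochroman-7-yl)oxy]-6-methylbenzoic acid
Conditions: CF3CO2H (10 vol %), 1,3,5-trimethoxybenzene (5 equiv), CH2Cl2, 0 to 20 °C
Reagents that add atoms: none
Why: Acidolysis through the stabilised 4-methoxybenzyl cation (trapped by the arene scavenger) should free the acid and the C8 phenol together, while the benzyl ether on the electron-poor ring A survives and no phenoxide is ever formed next to the ether.

Step 10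
Reactants: 15 4-(benzyloxy)-3-formyl-2-[(8-hydroxy-2,2,5-trimethyl-4-oxochroman-7-yl)oxy]-6-methylbenzoic acid
Product: 17 ring A O-benzyl depsidone (the target with its ring A hydroxyl as benzyl ether), via spirolactone dienone 16 (not isolated)
Conditions: PhI(OAc)2 (1.1 equiv), (CF3)2CHOH/CH2Cl2, 0 °C; then CF3CO2H (5 equiv), 0 to 20 °C
Reagents that add atoms: none
Why: Proposed new method: the C8 phenol of ring B exchanges onto trivalent iodine, loss of PhI makes C7 electrophilic (the ether oxygen it carries stabilises the charge), and the ring A carboxyl adds ipso there to give the spiro 1,3-benzodioxin-4-one ortho-quinone monoketal 16. Acid then protonates the C8 dienone carbonyl, the acyl carbonyl oxygen bridges C7 and C6 as a five-membered dioxolanylium ion, the C7–O bond opens and loss of the C6 proton rearomatises ring B, so the acyloxy group ends on C6. The closest known reactions are the spirolactonisation of phenolic acids with PhI(OAc)2 (Wessely-type ortho-quinol esters) and the acid-catalysed 1,2-acyloxy shift of ortho-quinol acetates (dienone–phenol type); their combination on a 2-aryloxybenzoic acid has not been shown. The spirolactone closes by 6-exo-trig attack of the carboxyl on C7, and the seven-membered lactone arises by ring expansion of that spirolactone through the 1,2-shift. The spiro carbon of 16 is formed racemic and is erased on rearomatisation, so no stereocontrol is needed. The step needs ipso attack at C7 and not at C5 or C8a, then migration to C6: the tether reaches only C7 in a six-membered ring, the non-nucleophilic fluoroalcohol keeps outside nucleophiles away, only C6 has a hydrogen whose loss restores the arene, and ring A is spared because its phenol is benzylated.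

Step 11
Reactants: 17 ring A O-benzyl depsidone
Product: 18 target depsidone CNP0271978.0
Conditions: BCl3 (3 equiv), pentamethylbenzene (5 equiv), CH2Cl2, −78 to −40 °C; MeOH
Reagents that add atoms: none
Why: Lewis acid debenzylation of an aryl benzyl ether, helped by chelation of boron between the ether oxygen and the ortho formyl group; pentamethylbenzene traps the benzyl cation, and the aryl lactone, diaryl ether and chromanone should survive at low temperature.

**Compound list**
1 | 3-fluoro-5-methylphenol | Cc1cc(O)cc(F)c1 | starting material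
2 | 4-bromo-3-fluoro-5-methylphenol | Cc1cc(O)cc(F)c1Br | intermediate
3 | 5-(benzyloxy)-2-bromo-1-fluoro-3-methylbenzene | Cc1cc(OCc2ccccc2)cc(F)c1Br | intermediate
4 | [6-(benzyloxy)-3-bromo-2-fluoro-4-methylphenyl]lithium | Cc1cc(OCc2ccccc2)c([Li])c(F)c1Br | intermediate
5 | 6-(benzyloxy)-3-bromo-2-fluoro-4-methylbenzaldehyde | Cc1cc(OCc2ccccc2)c(C=O)c(F)c1Br | intermediate
6 | 4-methoxybenzyl 4-(benzyloxy)-2-fluoro-3-formyl-6-methylbenzoate | Cc1cc(OCc2ccccc2)c(C=O)c(F)c1C(=O)OCc1ccc(OC)cc1 | intermediate
7 | 3,4,5-trimethoxytoluene | COc1cc(C)cc(OC)c1OC | starting material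
8 | 5-methylpyrogallol (5-methylbenzene-1,2,3-triol) | Cc1cc(O)c(O)c(O)c1 | intermediate
9 | 3,3-dimethylacrylic acid | CC(C)=CC(=O)O | starting material
10 | 3-methyl-1-(2,3,4-trihydroxy-6-methylphenyl)but-2-en-1-one | CC(C)=CC(=O)c1c(C)cc(O)c(O)c1O | intermediate
11 | 7,8-dihydroxy-2,2,5-trimethylchroman-4-one | Cc1cc(O)c(O)c2c1C(=O)CC(C)(C)O2 | intermediate
12 | disodium 2,2,5-trimethyl-4-oxochroman-7,8-diolate | Cc1cc([O-])c([O-])c2c1C(=O)CC(C)(C)O2.[Na+].[Na+] | intermediate
13 | 7-hydroxy-8-[(4-methoxybenzyl)oxy]-2,2,5-trimethylchroman-4-one | Cc1cc(O)c(OCc3ccc(OC)cc3)c2c1C(=O)CC(C)(C)O2 | intermediate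
14 | 4-methoxybenzyl 4-(benzyloxy)-3-formyl-2-({8-[(4-methoxybenzyl)oxy]-2,2,5-trimethyl-4-oxochroman-7-yl}oxy)-6-methylbenzoate | Cc1cc(OCc2ccccc2)c(C=O)c(Oc2cc(C)c3c(c2OCc4ccc(OC)cc4)OC(C)(C)CC3=O)c1C(=O)OCc5ccc(OC)cc5 | intermediate
15 | 4-(benzyloxy)-3-formyl-2-[(8-hydroxy-2,2,5-trimethyl-4-oxochroman-7-yl)oxy]-6-methylbenzoic acid | Cc1cc(OCc2ccccc2)c(C=O)c(Oc2cc(C)c3c(c2O)OC(C)(C)CC3=O)c1C(=O)O | intermediate
16 | racemic spirolactone dienone: 7-(benzyloxy)-8-formyl-5-methyl-4H-1,3-benzodioxin-4-one spiro-joined at its C2 to C7 of 2,2,5-trimethyl-2,3-dihydrochromene-4,8-dione | Cc1cc(OCc2ccccc2)c(C=O)c3c1C(=O)OC1(O3)C=C(C)C2=C(OC(C)(C)CC2=O)C1=O | intermediate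
17 | ring A O-benzyl depsidone: seven-membered lactone with ester oxygen on chromanone C6 and ether oxygen on chromanone C7; ring A carries CH3 ortho to the lactone carbonyl, OBn para to it and CHO between OBn and the ether oxygen; chromanone part 8-hydroxy-2,2,5-trimethyl | Cc1cc(OCc4ccccc4)c(C=O)c2c1C(=O)Oc1c(C)c3c(c(O)c1O2)OC(C)(C)CC3=O | intermediate
18 | target depsidone CNP0271978.0 (as 17, with free ring A hydroxyl) | Cc1cc(O)c(C=O)c2c1C(=O)Oc1c(C)c3c(c(O)c1O2)OC(C)(C)CC3=O | target

**Step count**
Total: 11 steps. Longest linear sequence: 8 steps (steps 1–4 and 8–11, from 3-fluoro-5-methylphenol).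

**Steps most likely to fail**

Step 10. The oxidised ring B may be captured by an outside nucleophile at C5, or lose a methyl proton to a para-quinone methide, instead of lactonising ipso. The mixed acyl ketal may also ionise or hydrolyse with loss of ring A instead of undergoing the 1,2-shift, and the dienone may dimerise by Diels–Alder reaction. The fallback uses known chemistry and sets out from 14. Bromination with NBS in MeCN at 0 °C should go to C6 of ring B, the position para to the pyran oxygen, and give the 6-bromo diaryl ether F1. Saponification of its ester (LiOH, THF/H2O, 40 °C), with O8 still protected so that no ortho-phenoxide arises, gives the bromo acid F2. An intramolecular Ullmann-type coupling of the carboxylate with the aryl bromide (CuI, 1,10-phenanthroline, Cs2CO3, toluene, 110 °C; monovalent copper catalysis) closes the seven-membered lactone to the 8-O-(4-methoxybenzyl) depsidone F3. CF3CO2H with 1,3,5-trimethoxybenzene in CH2Cl2 then removes the 4-methoxybenzyl ether, and the route is rejoined at 17.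

Step 7. The dianion may be alkylated with poor site selectivity (at O7 or twice), and the catecholate may be oxidised by air. The fallback sets out from 11 and blocks the more acidic oxygen first. Allyl bromide (1.0 equiv) with KHCO3 in DMF at 20 °C, where only the 7-OH is ionised, gives 7-(allyloxy)-8-hydroxy-2,2,5-trimethylchroman-4-one F4. 4-Methoxybenzyl chloride with K2CO3 in DMF gives 7-(allyloxy)-8-[(4-methoxybenzyl)oxy]-2,2,5-trimethylchroman-4-one F5. Pd(PPh3)4 with morpholine in THF removes the allyl group and returns to 13.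

Step 4. Alcoholysis of the hindered aroyl-palladium intermediate by a benzylic alcohol may be slow and give way to hydrodebromination, or the alcohol may displace the activated fluoride. The fallback sets out from 5 and replaces the catalytic carbonylation by halogen–lithium exchange. Ethylene glycol with TsOH in toluene under water removal gives 2-[6-(benzyloxy)-3-bromo-2-fluoro-4-methylphenyl]-1,3-dioxolane F6. n-BuLi in THF at −78 °C gives [4-(benzyloxy)-3-(1,3-dioxolan-2-yl)-2-fluoro-6-methylphenyl]lithium F7, which is quenched with CO2 to 4-(benzyloxy)-3-(1,3-dioxolan-2-yl)-2-fluoro-6-methylbenzoic acid F8. 4-Methoxybenzyl chloride with KHCO3 in DMF gives 4-methoxybenzyl 4-(benzyloxy)-3-(1,3-dioxolan-2-yl)-2-fluoro-6-methylbenzoate F9. Mild acetal hydrolysis (pyridinium tosylate, acetone/H2O, 50 °C) returns to 6.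

**Further compounds**
F1 | step 10 | 4-methoxybenzyl 4-(benzyloxy)-2-({6-bromo-8-[(4-methoxybenzyl)oxy]-2,2,5-trimethyl-4-oxochroman-7-yl}oxy)-3-formyl-6-methylbenzoate | Cc1cc(OCc2ccccc2)c(C=O)c(Oc2c(Br)c(C)c3c(c2OCc4ccc(OC)cc4)OC(C)(C)CC3=O)c1C(=O)OCc5ccc(OC)cc5
F2 | step 10 | 4-(benzyloxy)-2-({6-bromo-8-[(4-methoxybenzyl)oxy]-2,2,5-trimethyl-4-oxochroman-7-yl}oxy)-3-formyl-6-methylbenzoic acid | Cc1cc(OCc2ccccc2)c(C=O)c(Oc2c(Br)c(C)c3c(c2OCc4ccc(OC)cc4)OC(C)(C)CC3=O)c1C(=O)O
F3 | step 10 | ring A O-benzyl, 8-O-(4-methoxybenzyl) depsidone (17 with its C8 hydroxyl as 4-methoxybenzyl ether) | Cc1cc(OCc4ccccc4)c(C=O)c2c1C(=O)Oc1c(C)c3c(c(OCc5ccc(OC)cc5)c1O2)OC(C)(C)CC3=O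
F4 | step 7 | 7-(allyloxy)-8-hydroxy-2,2,5-trimethylchroman-4-one | Cc1cc(OCC=C)c(O)c2c1C(=O)CC(C)(C)O2
F5 | step 7 | 7-(allyloxy)-8-[(4-methoxybenzyl)oxy]-2,2,5-trimethylchroman-4-one | Cc1cc(OCC=C)c(OCc3ccc(OC)cc3)c2c1C(=O)CC(C)(C)O2
F6 | step 4 | 2-[6-(benzyloxy)-3-bromo-2-fluoro-4-methylphenyl]-1,3-dioxolane | Cc1cc(OCc2ccccc2)c(C2OCCO2)c(F)c1Br
F7 | step 4 | [4-(benzyloxy)-3-(1,3-dioxolan-2-yl)-2-fluoro-6-methylphenyl]lithium | Cc1cc(OCc2ccccc2)c(C2OCCO2)c(F)c1[Li]
F8 | step 4 | 4-(benzyloxy)-3-(1,3-dioxolan-2-yl)-2-fluoro-6-methylbenzoic acid | Cc1cc(OCc2ccccc2)c(C2OCCO2)c(F)c1C(=O)O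
F9 | step 4 | 4-methoxybenzyl 4-(benzyloxy)-3-(1,3-dioxolan-2-yl)-2-fluoro-6-methylbenzoate | Cc1cc(OCc2ccccc2)c(C2OCCO2)c(F)c1C(=O)OCc1ccc(OC)cc1
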